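(Readings and results stem from a simulated flask for substances that don't exist, noise included.)

1. The ratio I read first was L lost per hour over L still there, in fractions of the J charge. J is the limiting reagent, and I counted L left as J left plus the excess 0.100, one L gone per J gone, a balance that leaves out any L held as Z or E.

| setting | alder | birch | cedar | south | south-west | north | west |
|---|---|---|---|---|---|---|---|
| J | 0.14 M | 0.14 M | 0.14 M | 0.14 M | 0.14 M | 0.14 M | 0.14 M (fed, over 40 h) |
| L | 1.1 equiv | 1.1 equiv | 1.1 equiv | 1.10 equiv (fed, over 40 h) | 1.10 equiv (in portions, 2, over 40 h) | 1.10 equiv | 1.10 equiv |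
| X | 10 mol% | 14 mol% | 22 mol% | 10 mol% | 10 mol% | 10 mol% | 10 mol% |
| remark | run made earlier | run made earlier | run made earlier | all else is in the flask from the start; the feed brings no volume worth counting | first portion at the start, last at 40 h | everything together at the start | all else is in the flask from the start; the feed brings no volume worth counting |
| time |  |  |  | 50 h | 50 h | 50 h | 50 h |

| run | time / h | D / % | J / % |
|---|---|---|---|
| alder | 4.00 | 23 | 76 |
| alder | 6.00 | 37 | 58 |
| alder | 12.0 | 64 | 32 |
| alder | 20.0 | 87 | 15 |
| alder | 30.0 | 96 | 3 |
| alder | 48.0 | 101 | 0 |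
| birch | 6.00 | 45 | 49 |
| birch | 12.0 | 78 | 21 |
| birch | 20.0 | 93 | 6 |
| birch | 25.0 | 96 | 5 |
| birch | 30.0 | 101 | 0 |
| birch | 40.0 | 101 | 2 |
| cedar | 2.50 | 29 | 67 |
| cedar | 8.00 | 76 | 19 |
| cedar | 15.0 | 100 | 4 |
| cedar | 20.0 | 97 | 6 |
| cedar | 30.0 | 97 | 0 |
| cedar | 40.0 | 98 | 0 |

(scatter of a reading: 2 percentage points)

- the numbers in the tables scatter with a standard deviation of 2 percentage points
- steps thought possible: L + X -> Z; J + Z -> E; E -> X + D

- the best flask by amount of D, in percent of the J charged; "all alike" if 1.5 percentage points covers them all (south / south-west / north / west / all alike)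
- amount of D at the end, in percent of the J charged, south
- amount of D at the end, in percent of the J charged, south-west
- amount of D at the end, in percent of the J charged, north
- amount of D at the end, in percent of the J charged, west

2. In alder that ratio came to 0.0802 h⁻¹ by 12.0 h and 0.0741 h⁻¹ by 20.0 h. I carried the first reading as the turnover of L, an apparent pseudo-first-order constant. Cedar, with 2.20 times the X of alder, read 0.167 h⁻¹, which is 2.08 times the turnover, so I let it follow the loading.

3. My reckoned rate for north began at 0.0883 h⁻¹ of the J charge. In that reckoning falling L slowed it to 1.81 % of that start by 50 h. Summed, the rate came to 1.08 of the J charge, more than J could supply, so I put D at 100 %.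

4. In my reckoning for south-west the first portion began the rate at half of north's, and by 40 h it had slowed to 4.04 % of that. The last portion restarted it, and over the 10.0 h left the rate fell to 0.448 of that restart. Summed, that gave 83.1 %.

5. In my reckoning south's rate grew with the feed, and the L standing at 40 h then faded by that same factor, which gave 95.3 %. West starts without J, a case the readings don't show, so I made no figure for it. Of my figures, north stood highest.

6. The forecast chose north, with south 93 %, south-west 82 %, north 100 % and west 97 %, holding that “the later steps are fast”. My south and south-west stood slightly above it.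

7. The flasks gave south 94.8 %, south-west 82.9 %, north 99.8 % and west 94.3 %, so north was best.

    L + X → Z (k = 0.00460 M⁻¹ s⁻¹)
    J + Z → E (k = 0.00430 M⁻¹ s⁻¹)
    E → X + D (k = 6.70 × 10⁻⁴ s⁻¹)

The neighbouring flask was north with X cut to 2.5 mol%, a quarter of its loading. I scaled the turnover to 0.0201 h⁻¹, so my reckoned rate stood at 36.7 % of its start by 50 h, and the summed rate used 69.7 % of the J charge in L. That neighbour kept 36.6 % of its own L and gave 68.2 % of D.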